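Multiply the plateau of target by the charge of second substrate, and carry that product from flask to flask.

| flask | starting material | second substrate | coupling partner | free catalyst | remark | time |
|---|---|---|---|---|---|---|
| eta | 1 mM | 1.2 mM | 1.8 mM | 25 µM | run made earlier |  |
| zeta | 1 mM | 1.7 mM | 1.8 mM | 25 µM | run made earlier |  |
| gamma | 1 mM | 2.7 mM | 1.8 mM | 25 µM | run made earlier |  |
| south-west | 1.0 mM | 1.00 mM | 1.80 mM | 25 µM |  | 3.0 min |
| west | 1.0 mM | 1.50 mM | 1.80 mM | 25 µM |  | 3.0 min |
| north | 1.0 mM | 2.50 mM | 1.80 mM | 25 µM |  | 3.0 min |

| run | time / s | target / % |
|---|---|---|
| eta | 12.0 | 5.6 |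
| eta | 30.0 | 11.8 |
| eta | 60.0 | 18.2 |
| eta | 90.0 | 23.4 |
| eta | 120 | 20.6 |
| zeta | 10.0 | 2.4 |
| zeta | 20.0 | 7.7 |
| zeta | 40.0 | 10.1 |
| zeta | 60.0 | 13.5 |
| zeta | 120 | 15.3 |
| gamma | 12.0 | 2.9 |
| gamma | 30.0 | 4.5 |
| gamma | 60.0 | 7.6 |
| gamma | 90.0 | 8.0 |
| gamma | 120 | 7.0 |

(standard deviation of a reading: 1 percentage point)

- a species is counted by the starting material in it: one homo dimer counts as two
- steps thought possible: 2 starting material -> homo dimer; second substrate + free catalyst <-> catalyst intermediate B; coupling partner + catalyst intermediate A -> free catalyst + target; starting material + free catalyst <-> catalyst intermediate A; coupling partner + catalyst intermediate B -> free catalyst + second product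
- "hardly changes" means that all values lie within two and a half points (for a concentration: within two and a half percent of the largest)

* amount of target at the end, in percent of the starting material charged for south-west, west, north, in this order
* how the row runs (rises all the way / rises, then falls / falls, then rises / falls all the way / hardly changes)

Turn the time first. In the gamma run, target reads 8.0% at 90.0 s and 7.0% at 120 s. That is a difference of 1 percentage point, against a scatter of 1 point. So, by hand, going on to 3.0 min should add little, and you may read the end of each new flask as a plateau.

Now turn second substrate. It can bind free catalyst as catalyst intermediate B, so a larger charge should leave less catalyst for the target route. The readings agree. The plateau, read as the mean of the last two readings, is 22.0% in the eta run at 1.2 mM, and 7.50% in the gamma run at 2.7 mM.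

Call plateau times charge the holding product, H 0.264 mM; that value is the eta run's. If the yield ran as one over the charge, H would stay constant. The gamma run gives 0.203 mM, lower than the eta value, so expect H to sag at high charge.

Dividing the eta value by the new charges, your reckoning gives 26.4% for south-west, 17.6% for west and 10.6% for north. The row falls all the way.

The forecast says 27%, 18% and 9.5%, and falls all the way: “Second substrate holds catalyst as intermediate B, so it starves the target route.” At north your figure stands above the forecast's.

The flasks give 27.8%, 19.0% and 8.99%, and the row falls all the way.

    2 starting material → homo dimer (k = 43.0 M⁻¹ s⁻¹)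
    second substrate + free catalyst ⇌ catalyst intermediate B (K = 2400 M⁻¹, k = 1.00 × 10⁵ M⁻¹ s⁻¹)
    coupling partner + catalyst intermediate A → free catalyst + target (k = 2000 M⁻¹ s⁻¹)
    starting material + free catalyst ⇌ catalyst intermediate A (K = 800 M⁻¹, k = 2200 M⁻¹ s⁻¹)
    coupling partner + catalyst intermediate B → free catalyst + second product (k = 1800 M⁻¹ s⁻¹)

Carry H to south-west: plateau times charge there is 0.278 mM, against 0.264 mM from the eta run. On north the same product is 0.225 mM, lower than H. In north, catalyst intermediate B is the resting state, with 65.6% of the catalyst charged at 1.50 min. Switch off the binding of second substrate to free catalyst, and north climbs from 8.99% to 43.6%, while the change from south-west to north goes from −19 points to 0 points.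

The runs are calculated from invented constants; scatter was added.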